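The six-membered ring holds a tetrasubstituted alkene (C3=C4, ring numbered from the side-chain carbon C1) flanked by two carbinol carbons, C2 and C5. This ene-1,4-dioxygen array is the retron of a furan–alkyne Diels–Alder adduct. Furan and methyl 3-bromopropiolate, two flat achiral molecules, combine to form C2–C3 and C4–C5 in one operation. This closes the carbocycle as a 7-oxanorbornadiene, whose oxygen bridge is a temporary ring. The bridge then relays all stereochemistry: enantioselective exo ring opening with a masked acetaldehyde nucleophile sets C1 and C2 cis, and this pair shields one face for dihydroxylation at C5/C6. Bromine becomes the heptenyl group, the ester the CH2OH.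

Key step: step 2

Assumption: the enantiomer of the ligand in step 3 is chosen so that it sends the alkenyl group to C5 of (1R,4S)-4, ligand control being expected by analogy with meso oxabicyclic alkenes.

Step 1
Reactants: 1 methyl propiolate
Product: 2 methyl 3-bromopropiolate
Conditions: NBS (1.1 equiv), AgNO3 (10 mol %), acetone, rt
Reagents that add atoms: N-bromosuccinimide, O=C1CCC(=O)N1Br
Why: Silver-catalysed electrophilic bromination of a terminal alkyne replaces the acetylenic hydrogen by bromine without touching the ester, and no stereocentre is formed.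

Step 2
Reactants: 2 methyl 3-bromopropiolate; 3 furan
Product: 4 (±)-methyl 3-bromo-7-oxabicyclo[2.2.1]hepta-2,5-diene-2-carboxylate
Conditions: furan (5 equiv), toluene, sealed tube, 80 °C, 24 h
Reagents that add atoms: none
Why: The step is a concerted, normal-electron-demand [4+2] cycloaddition in which the furan HOMO adds suprafacially through its two α-carbons across the alkyne, whose LUMO is lowered by the ester and by bromine, so that the bridgehead–C(ester) and bridgehead–C(Br) bonds form in the same event. The closest known reaction type is the thermal Diels–Alder reaction of furans with 3-halopropiolates and acetylenedicarboxylates. The six-membered carbocycle is closed intermolecularly in the [4+2] mode and appears as the boat of a 7-oxabicyclo[2.2.1]heptadiene, the furan oxygen becoming a one-atom bridge that is opened later. The two new stereocentres, bridgeheads C1 and C4, are locked cis by the bridge, so control is relative only: 4 is racemic and its enantiomers are sorted in step 3. No regiochemical question arises because furan is C2v-symmetric. The step needs mono-addition without cycloreversion or aromatisation, which the hindered, fully substituted bromoacrylate alkene of 4 (a poor dienophile for a second furan), the excess of furan and acid-free heating at 80 °C should secure.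

Step 3
Reactants: 4 (±)-methyl 3-bromo-7-oxabicyclo[2.2.1]hepta-2,5-diene-2-carboxylate; 5 (E)-2-(2-ethoxyethenyl)-4,4,5,5-tetramethyl-1,3,2-dioxaborolane
Product: 6 methyl (3S,4R)-2-bromo-4-[(E)-2-ethoxyethenyl]-3-hydroxycyclohexa-1,5-diene-1-carboxylate
Conditions: 5 (1.3 equiv), [Rh(cod)(OH)]2 (2.5 mol %), the Josiphos ligand 1-[2-(diphenylphosphino)ferrocenyl]ethyl-di-tert-butylphosphine (6 mol %, usual commercial diastereomer, whichever enantiomer leads to (3S,4R)-6), THF/H2O 10:1, rt; chromatography on Et3N-deactivated silica
Reagents that add atoms: none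
Why: This is a rhodium-catalysed asymmetric ring opening of an oxabicyclic alkene with an organoboron reagent, run as a regiodivergent reaction on the racemate: the alkenyl–rhodium species adds to the unsubstituted C5=C6 alkene from the exo face (syn to the bridge) and β-oxygen elimination follows, which places OH and alkenyl cis, while the ligand picks the same local alkene carbon in both enantiomers, so that only (1R,4S)-4 gives 6 (C1–O broken, C4–O kept) and the other enantiomer gives a separable constitutional isomer.

Step 4
Reactants: 6 methyl (3S,4R)-2-bromo-4-[(E)-2-ethoxyethenyl]-3-hydroxycyclohexa-1,5-diene-1-carboxylate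
Product: 7 methyl (3aS,7aS)-7-bromo-2-ethoxy-2,3,3a,7a-tetrahydro-1-benzofuran-6-carboxylate (cis-fused, epimers at C2)
Conditions: PPTS (5 mol %), 4 Å molecular sieves, CH2Cl2, 0 °C to rt
Reagents that add atoms: none
Why: In this acid-catalysed intramolecular acetalisation, protonation of the enol ether gives an oxocarbenium ion that the cis hydroxyl captures in a 5-exo-trig closure, masking aldehyde and alcohol together, while ester and bromine on the diene disfavour ionisation at the carbinol carbon and hence dehydration to an arene; the acetal carbon forms as an inconsequential epimer mixture.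

Step 5
Reactants: 7 methyl (3aS,7aS)-7-bromo-2-ethoxy-2,3,3a,7a-tetrahydro-1-benzofuran-6-carboxylate
Product: 8 methyl (3aS,4S,5R,7aS)-7-bromo-2-ethoxy-4,5-dihydroxy-2,3,3a,4,5,7a-hexahydro-1-benzofuran-6-carboxylate
Conditions: OsO4 (2 mol %), NMO (1.2 equiv), acetone/H2O 4:1, 0 °C to rt
Reagents that add atoms: osmium tetroxide, O=[Os](=O)(=O)=O; N-methylmorpholine N-oxide, C[N+]1([O-])CCOCC1; water, O
Why: In this catalytic OsO4/NMO syn-dihydroxylation the reagent should add to the only unhindered, non-deactivated alkene (C4=C5, not the tetrasubstituted bromoacrylate) from the convex face opposite to the cis-fused tetrahydrofuran ring, which sets both new carbinol centres cis to each other and trans to the C3a substituent.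

Step 6
Reactants: 8 methyl (3aS,4S,5R,7aS)-7-bromo-2-ethoxy-4,5-dihydroxy-2,3,3a,4,5,7a-hexahydro-1-benzofuran-6-carboxylate
Product: 9 (3aS,4S,5R,7aS)-7-bromo-2-ethoxy-6-(hydroxymethyl)-2,3,3a,4,5,7a-hexahydro-1-benzofuran-4,5-diol
Conditions: DIBAL-H (6 equiv), CH2Cl2, −78 to −40 °C; aq. potassium sodium tartrate work-up
Reagents that add atoms: none
Why: DIBAL-H effects 1,2-reduction of the α,β-unsaturated ester to the allylic alcohol while this is still the only ester in the molecule; vinyl bromide and acetal are inert at low temperature and no stereocentre is touched.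

Step 7
Reactants: 9 (3aS,4S,5R,7aS)-7-bromo-2-ethoxy-6-(hydroxymethyl)-2,3,3a,4,5,7a-hexahydro-1-benzofuran-4,5-diol
Product: 10 (3aS,4S,5R,7aS)-7-bromo-6-(hydroxymethyl)-2,3,3a,4,5,7a-hexahydro-1-benzofuran-2,4,5-triol (lactol, epimers at C2)
Conditions: 0.1 M aq. HCl/THF 1:1, rt
Reagents that add atoms: water, O
Why: This is an acid-catalysed acetal hydrolysis, and a 2-alkoxytetrahydrofuran hydrolyses under much milder acid than is needed to ionise the bromine-deactivated allylic alcohols, so the four ring stereocentres should stay intact.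

Step 8
Reactants: 10 (3aS,4S,5R,7aS)-7-bromo-6-(hydroxymethyl)-2,3,3a,4,5,7a-hexahydro-1-benzofuran-2,4,5-triol; 11 ethyl 2-(triphenylphosphoranylidene)propanoate
Product: 13 ethyl (2E)-4-[(1S,2S,5R,6S)-3-bromo-2,5,6-trihydroxy-4-(hydroxymethyl)cyclohex-3-en-1-yl]-2-methylbut-2-enoate, via hydroxy aldehyde 12 (not isolated)
Conditions: 11 (1.5 equiv), PhCO2H (10 mol %), THF, 60 °C
Reagents that add atoms: none
Why: This is a Wittig olefination of a lactol through its open-chain tautomer, in which the stabilised α-methyl ylide should give the E-trisubstituted enoate, needs no added base and tolerates the free hydroxyls.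

Step 9
Reactants: 13 ethyl (2E)-4-[(1S,2S,5R,6S)-3-bromo-2,5,6-trihydroxy-4-(hydroxymethyl)cyclohex-3-en-1-yl]-2-methylbut-2-enoate; 14 (E)-hept-1-en-1-ylboronic acid
Product: 15 ethyl (2E)-4-[(1R,2S,5R,6S)-3-[(1E)-hept-1-en-1-yl]-2,5,6-trihydroxy-4-(hydroxymethyl)cyclohex-3-en-1-yl]-2-methylbut-2-enoate
Conditions: 14 (1.5 equiv), Pd(OAc)2 (5 mol %), SPhos (10 mol %), K3PO4 (3 equiv), THF/H2O 10:1, 50 °C
Reagents that add atoms: none
Why: The Suzuki–Miyaura coupling of a vinyl bromide with an alkenylboronic acid retains the geometry of both partners, tolerates free hydroxyls, and comes after dihydroxylation and after the last acidic step so that the diene meets neither.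

Step 10
Reactants: 15 ethyl (2E)-4-[(1R,2S,5R,6S)-3-[(1E)-hept-1-en-1-yl]-2,5,6-trihydroxy-4-(hydroxymethyl)cyclohex-3-en-1-yl]-2-methylbut-2-enoate
Product: 17 pestallic acid P, via lithium carboxylate 16 (not isolated)
Conditions: LiOH (5 equiv), THF/H2O 2:1, 0 °C to rt; then 0.1 M HCl to pH 4, 0 °C
Reagents that add atoms: lithium hydroxide, [Li+].[OH-]
Why: Saponification of the unhindered ethyl enoate followed by gentle acidification frees the acid without epimerisable centres being involved and without ionising the dienylic carbinol.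

Compound list
1 | methyl propiolate | C#CC(=O)OC | starting material
2 | methyl 3-bromopropiolate | BrC#CC(=O)OC | intermediate
3 | furan | c1ccoc1 | starting material
4 | (±)-methyl 3-bromo-7-oxabicyclo[2.2.1]hepta-2,5-diene-2-carboxylate (racemate; the SMILES shows the (1R,4S) enantiomer that is carried on) | BrC1=C(C(=O)OC)[C@H]2C=C[C@@H]1O2 | intermediate
5 | (E)-2-(2-ethoxyethenyl)-4,4,5,5-tetramethyl-1,3,2-dioxaborolane | CCO/C=C/B1OC(C)(C)C(C)(C)O1 | starting material
6 | methyl (3S,4R)-2-bromo-4-[(E)-2-ethoxyethenyl]-3-hydroxycyclohexa-1,5-diene-1-carboxylate (OH and alkenyl cis) | BrC1=C(C(=O)OC)C=C[C@H](/C=C/OCC)[C@@H]1O | intermediate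
7 | methyl (3aS,7aS)-7-bromo-2-ethoxy-2,3,3a,7a-tetrahydro-1-benzofuran-6-carboxylate (cis-fused, C2 epimers) | BrC1=C(C(=O)OC)C=C[C@H](CC(OCC)O2)[C@@H]12 | intermediate
8 | methyl (3aS,4S,5R,7aS)-7-bromo-2-ethoxy-4,5-dihydroxy-2,3,3a,4,5,7a-hexahydro-1-benzofuran-6-carboxylate (diol opposite to the tetrahydrofuran ring) | BrC1=C(C(=O)OC)[C@@H](O)[C@@H](O)[C@H](CC(OCC)O2)[C@@H]12 | intermediate
9 | (3aS,4S,5R,7aS)-7-bromo-2-ethoxy-6-(hydroxymethyl)-2,3,3a,4,5,7a-hexahydro-1-benzofuran-4,5-diol | BrC1=C(CO)[C@@H](O)[C@@H](O)[C@H](CC(OCC)O2)[C@@H]12 | intermediate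
10 | (3aS,4S,5R,7aS)-7-bromo-6-(hydroxymethyl)-2,3,3a,4,5,7a-hexahydro-1-benzofuran-2,4,5-triol (lactol) | BrC1=C(CO)[C@@H](O)[C@@H](O)[C@H](CC(O)O2)[C@@H]12 | intermediate
11 | ethyl 2-(triphenylphosphoranylidene)propanoate | CCOC(=O)C(C)=P(c1ccccc1)(c1ccccc1)c1ccccc1 | starting material
12 | 2-[(1S,2S,5R,6S)-3-bromo-2,5,6-trihydroxy-4-(hydroxymethyl)cyclohex-3-en-1-yl]acetaldehyde (open form of 10, not isolated) | BrC1=C(CO)[C@@H](O)[C@@H](O)[C@H](CC=O)[C@@H]1O | intermediate
13 | ethyl (2E)-4-[(1S,2S,5R,6S)-3-bromo-2,5,6-trihydroxy-4-(hydroxymethyl)cyclohex-3-en-1-yl]-2-methylbut-2-enoate | BrC1=C(CO)[C@@H](O)[C@@H](O)[C@H](C/C=C(\C)C(=O)OCC)[C@@H]1O | intermediate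
14 | (E)-hept-1-en-1-ylboronic acid | CCCCC/C=C/B(O)O | starting material
15 | ethyl (2E)-4-[(1R,2S,5R,6S)-3-[(1E)-hept-1-en-1-yl]-2,5,6-trihydroxy-4-(hydroxymethyl)cyclohex-3-en-1-yl]-2-methylbut-2-enoate | CCCCC/C=C/C1=C(CO)[C@@H](O)[C@@H](O)[C@H](C/C=C(\C)C(=O)OCC)[C@@H]1O | intermediate
16 | lithium salt of 17 (not isolated) | CCCCC/C=C/C1=C(CO)[C@@H](O)[C@@H](O)[C@H](C/C=C(\C)C(=O)[O-])[C@@H]1O.[Li+] | intermediate
17 | pestallic acid P, (2E)-4-[(1R,2S,5R,6S)-3-[(1E)-hept-1-en-1-yl]-2,5,6-trihydroxy-4-(hydroxymethyl)cyclohex-3-en-1-yl]-2-methylbut-2-enoic acid | CCCCC/C=C/C1=C(CO)[C@@H](O)[C@@H](O)[C@H](C/C=C(\C)C(=O)O)[C@@H]1O | target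

Total step count: 10. Longest linear sequence: 10 steps (from methyl propiolate).

Steps most likely to fail

Step 3. Ligand control over which bridgehead C–O bond breaks may be incomplete, because the bromine/ester bias of the far alkene can work against the catalyst. This would erode both regiodivergence and enantiopurity, and the step is the only source of absolute configuration. The fallback sets out from 4 and comes back at 6.
- The opening with 5 is run with the achiral ligand dppf on [Rh(cod)(OH)]2. It should give 6 together with its mirror-image dienol F1, beside the racemic regioisomeric dienol F2, which is removed by chromatography.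
- Immobilised Candida antarctica lipase B and vinyl acetate in MTBE at 30 °C, stopped near half conversion, should then convert the (3R)-carbinol into the acetate of the mirror-image dienol F3. In the empirical size model for lipases the bromoalkene side counts as the large group.
- This leaves 6 unreacted, so the absolute configuration comes from an enzymatic kinetic resolution instead of from ligand control.

Step 9. Oxidative addition into the hindered, unactivated tetrasubstituted C–Br bond between two allylic hydroxyls may be slow, so that protodeboronation of 14 and reductive debromination compete. The fallback sets out from 8 and comes back at 15.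
- The coupling is moved forward to 8, where the C–Br bond is the activated β-position of an acrylate. Under the same palladium system this should give the heptenyl dienoate acetal F4.
- DIBAL-H reduction should give the heptenyl triol acetal F5.
- Hydrolysis under buffered conditions (PPTS, wet acetone, rt), chosen because the carbinol is now dienylic, should give the heptenyl lactol F6.
- Wittig reaction of F6 with 11 should give 15.

Step 8. Ring opening of the lactol may be slow, and the freed C2 hydroxyl may add back to the new enoate (oxa-Michael closure to a tetrahydrofuran). The fallback sets out from 10 and comes back at 13.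
- Excess methylenetriphenylphosphorane (from MePPh3Br and KHMDS, THF, 0 °C) should convert 10 into the allyl tetraol F7.
- Cross-metathesis of F7 with excess ethyl methacrylate (second-generation Hoveyda–Grubbs catalyst, CH2Cl2, 40 °C) should build the E-trisubstituted enoate 13 under neutral conditions.

Further compounds
F1 | step 3 | methyl (3R,4S)-2-bromo-4-[(E)-2-ethoxyethenyl]-3-hydroxycyclohexa-1,5-diene-1-carboxylate (mirror image of 6) | BrC1=C(C(=O)OC)C=C[C@@H](/C=C/OCC)[C@H]1O
F2 | step 3 | (±)-methyl cis-2-bromo-5-[(E)-2-ethoxyethenyl]-6-hydroxycyclohexa-1,3-diene-1-carboxylate (racemate, one enantiomer drawn) | COC(=O)C1=C(Br)C=C[C@H](/C=C/OCC)[C@@H]1O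
F3 | step 3 | methyl (3R,4S)-3-acetoxy-2-bromo-4-[(E)-2-ethoxyethenyl]cyclohexa-1,5-diene-1-carboxylate | BrC1=C(C(=O)OC)C=C[C@@H](/C=C/OCC)[C@H]1OC(C)=O
F4 | step 9 | methyl 2-ethoxy-7-[(1E)-hept-1-en-1-yl]-4,5-dihydroxy-2,3,3a,4,5,7a-hexahydro-1-benzofuran-6-carboxylate (ring configuration as in 8) | CCCCC/C=C/C1=C(C(=O)OC)[C@@H](O)[C@@H](O)[C@H](CC(OCC)O2)[C@@H]12
F5 | step 9 | 2-ethoxy-7-[(1E)-hept-1-en-1-yl]-6-(hydroxymethyl)-2,3,3a,4,5,7a-hexahydro-1-benzofuran-4,5-diol (ring configuration as in 9) | CCCCC/C=C/C1=C(CO)[C@@H](O)[C@@H](O)[C@H](CC(OCC)O2)[C@@H]12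
F6 | step 9 | 7-[(1E)-hept-1-en-1-yl]-6-(hydroxymethyl)-2,3,3a,4,5,7a-hexahydro-1-benzofuran-2,4,5-triol (ring configuration as in 10) | CCCCC/C=C/C1=C(CO)[C@@H](O)[C@@H](O)[C@H](CC(O)O2)[C@@H]12
F7 | step 8 | 4-bromo-5-(hydroxymethyl)-2-(prop-2-en-1-yl)cyclohex-4-ene-1,3,6-triol (ring configuration as in 13) | BrC1=C(CO)[C@@H](O)[C@@H](O)[C@H](CC=C)[C@@H]1O
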